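**Retrosynthetic overview**

1. 18 ⇐ 17 (HF): ring C (O1–C2–C3–C4–C4a–C8a) is the last ring closed, by ring-closing metathesis across C3=C4 of 16, with C4 carried as a silyl enol ether and ethene lost.
2. Enabling feature: ring C is a β-aryloxy ketone whose C4=O lies peri to the C5–OH of ring A. Its enol form has a C3=C4 bond (the metathesis site); O4 and O5 can be bridged by tBu2Si into a temporary six-membered ring (C5–C4a–C4–O–Si–O) that points C4=CH2 towards O1; and O1–C2H(Ph)–CH=CH2 is the branched product of an Ir allylic etherification. The two OH groups ortho to the acetyl group of 12 are equivalent, so either can take either role.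
3. 16 ⇐ 13 + cinnamyl carbonate 14 (Ir, sets C2); 13 ⇐ 12 (tBu2Si(OTf)2); 12 ⇐ Mitsunobu of the 4-OH of phloroacetophenone 11 with benzylic alcohol 10 (inversion at C8).
4. 10 ⇐ acrylate RCM (dihydropyranone, first ring made) ⇐ Brown allylboration of aldehyde 5 (sets C6) ⇐ (2S,3S)-3-phenylglycidol 1 (C7, C8) by C3-selective opening with PMBOH.
5. Ring order: lactone (step 7) → temporary silylene ring (step 10, removed in step 13) → ring C (step 12); the three benzene rings are bought.

Key step: step 12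

Remark: locants C6–C8 denote the lactone carbinol carbon and the two side-chain carbons (C8 benzylic); O1–C8a denote the chromanone; TBS = tert-butyldimethylsilyl, PMB = 4-methoxybenzyl.
Assumption: the (Sa,Sc,Sc)-BINOL-derived N,N-bis(1-phenylethyl)phosphoramidite–Ir catalyst gives the (S)-branched aryl ether from a cinnamyl carbonate; if the sense were opposite, the enantiomeric ligand would be used.

**Route**

Step 1
Reactants: 1 (2S,3S)-3-phenylglycidol
Product: 2 (2S,3R)-3-[(4-methoxybenzyl)oxy]-3-phenylpropane-1,2-diol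
Conditions: PMBOH (excess), Ti(OiPr)4 (1.5 equiv), PhMe, 70 °C; aq. tartaric acid work-up
Reagents that add atoms: 4-methoxybenzyl alcohol, COc1ccc(CO)cc1
Why: Ti(IV)-mediated regioselective opening of a 2,3-epoxy alcohol, in which the titanium-bound substrate is attacked by the alcohol at the benzylic C3 in an SN2 sense, so the future C8 is inverted (anti diol monoether) and the future C7 is untouched.

Step 2
Reactants: 2 (2S,3R)-3-[(4-methoxybenzyl)oxy]-3-phenylpropane-1,2-diol
Product: 3 (2S,3R)-1,2-bis(TBS-oxy)-3-(PMB-oxy)-3-phenylpropane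
Conditions: TBSCl (2.5 equiv), imidazole, DMF, 40 °C
Reagents that add atoms: tert-butyldimethylsilyl chloride, CC(C)(C)[Si](C)(C)Cl
Why: Exhaustive O-silylation of both hydroxyl groups with a silyl chloride and imidazole; no stereocentre is touched.

Step 3
Reactants: 3 (2S,3R)-1,2-bis(TBS-oxy)-3-(PMB-oxy)-3-phenylpropane
Product: 4 (2S,3R)-2-(TBS-oxy)-3-(PMB-oxy)-3-phenylpropan-1-ol
Conditions: HF·pyridine, pyridine, THF, 0 °C
Reagents that add atoms: none
Why: Selective fluoride-mediated desilylation, in which the unhindered primary TBS ether should cleave well before the secondary one and the PMB ether is inert.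

Step 4
Reactants: 4 (2S,3R)-2-(TBS-oxy)-3-(PMB-oxy)-3-phenylpropan-1-ol
Product: 5 (2R,3R)-2-(TBS-oxy)-3-(PMB-oxy)-3-phenylpropanal
Conditions: Dess–Martin periodinane, CH2Cl2, 0 °C → rt; used crude
Reagents that add atoms: none
Why: Dess–Martin oxidation of the primary alcohol under non-basic conditions, so the α-silyloxy stereocentre should not epimerise (the descriptor changes only because of CIP priorities).

Step 5
Reactants: 5 (2R,3R)-2-(TBS-oxy)-3-(PMB-oxy)-3-phenylpropanal
Product: 7 (1R,2S,3S)-2-(TBS-oxy)-1-(PMB-oxy)-1-phenylhex-5-en-3-ol, via diisopinocampheylborinate 6 (not isolated)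
Conditions: (−)-Ipc2B(allyl), Et2O, −78 °C; then 3 M NaOH, 30% H2O2, 0 °C → rt
Reagents that add atoms: (−)-B-allyldiisopinocampheylborane, C=CCB([C@@H]1C[C@@H]2C[C@H]([C@H]1C)C2(C)C)[C@@H]1C[C@@H]2C[C@H]([C@H]1C)C2(C)C
Why: Brown allylboration through a closed chair transition state, in which the (−)-Ipc reagent delivers allyl to the Si face and sets the (3S) carbinol (future C6) under reagent control, in line with the Felkin–Anh preference of the α-silyloxy aldehyde for the 2,3-anti product.

Step 6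
Reactants: 7 (1R,2S,3S)-2-(TBS-oxy)-1-(PMB-oxy)-1-phenylhex-5-en-3-ol
Product: 8 (1R,2S,3S)-2-(TBS-oxy)-1-(PMB-oxy)-1-phenylhex-5-en-3-yl acrylate
Conditions: acryloyl chloride, Et3N, DMAP (cat.), CH2Cl2, −20 → 0 °C
Reagents that add atoms: acryloyl chloride, C=CC(=O)Cl
Why: O-acylation of the secondary alcohol with an acid chloride and amine base, with retention at the carbinol carbon.

Step 7
Reactants: 8 (1R,2S,3S)-2-(TBS-oxy)-1-(PMB-oxy)-1-phenylhex-5-en-3-yl acrylate
Product: 9 (6S)-6-[(1S,2R)-1-(TBS-oxy)-2-(PMB-oxy)-2-phenylethyl]-5,6-dihydro-2H-pyran-2-one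
Conditions: Grubbs II (5 mol%), CH2Cl2 (5 mM), 40 °C
Reagents that add atoms: none
Why: Ring-closing metathesis of an acrylate with a terminal alkene, the standard entry to 6-substituted 5,6-dihydro-2H-pyran-2-ones; the ring enforces the cis alkene and no stereocentre is involved.

Step 8
Reactants: 9 (6S)-6-[(1S,2R)-1-(TBS-oxy)-2-(PMB-oxy)-2-phenylethyl]-5,6-dihydro-2H-pyran-2-one
Product: 10 (6S)-6-[(1R,2R)-1-(TBS-oxy)-2-hydroxy-2-phenylethyl]-5,6-dihydro-2H-pyran-2-one
Conditions: DDQ, CH2Cl2/pH 7 buffer (10:1), 0 °C → rt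
Reagents that add atoms: none
Why: Oxidative cleavage of the PMB ether with DDQ (hydride abstraction, then hydrolysis of the oxocarbenium ion), which should spare the silyl ether and the enoate and leaves the C8–O bond intact.

Step 9
Reactants: 10 (6S)-6-[(1R,2R)-1-(TBS-oxy)-2-hydroxy-2-phenylethyl]-5,6-dihydro-2H-pyran-2-one; 11 2',4',6'-trihydroxyacetophenone
Product: 12 (6S)-6-[(1S,2S)-2-(4-acetyl-3,5-dihydroxyphenoxy)-1-(TBS-oxy)-2-phenylethyl]-5,6-dihydro-2H-pyran-2-one
Conditions: 11 (1.5 equiv), PPh3, DIAD, THF, 0 °C → rt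
Reagents that add atoms: none
Why: Mitsunobu etherification, in which the 4-OH of 11 (the most acidic, and the only one not hydrogen-bonded to the acetyl group) displaces the activated benzylic C8–O in an SN2 sense, so C8 is inverted to the configuration of the target.

Step 10
Reactants: 12 (6S)-6-[(1S,2S)-2-(4-acetyl-3,5-dihydroxyphenoxy)-1-(TBS-oxy)-2-phenylethyl]-5,6-dihydro-2H-pyran-2-one
Product: 13 (6S)-6-[(1S,2S)-2-[(2,2-di-tert-butyl-5-hydroxy-4-methylidene-4H-1,3,2-benzodioxasilin-7-yl)oxy]-1-(TBS-oxy)-2-phenylethyl]-5,6-dihydro-2H-pyran-2-one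
Conditions: tBu2Si(OTf)2 (1.05 equiv), Et3N, CH2Cl2, −78 → 0 °C
Reagents that add atoms: di-tert-butylsilyl bis(trifluoromethanesulfonate), CC(C)(C)[Si](OS(=O)(=O)C(F)(F)F)(OS(=O)(=O)C(F)(F)F)C(C)(C)C
Why: Silyl triflate/amine silylation, in which one of the two equivalent phenols is O-silylated and the pendant Si–OTf then silylates the acetyl oxygen with soft enolisation, closing a six-membered silylene enol ether and leaving the other phenol free and no longer chelated.

Step 11
Reactants: 13 (6S)-6-[(1S,2S)-2-[(2,2-di-tert-butyl-5-hydroxy-4-methylidene-4H-1,3,2-benzodioxasilin-7-yl)oxy]-1-(TBS-oxy)-2-phenylethyl]-5,6-dihydro-2H-pyran-2-one; 14 (E)-cinnamyl methyl carbonate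
Product: 16 (6S)-6-[(1S,2S)-2-[(2,2-di-tert-butyl-4-methylidene-5-{[(1S)-1-phenylprop-2-en-1-yl]oxy}-4H-1,3,2-benzodioxasilin-7-yl)oxy]-1-(TBS-oxy)-2-phenylethyl]-5,6-dihydro-2H-pyran-2-one, via lithium phenoxide 15 (not isolated)
Conditions: LiHMDS (1.0 equiv), THF, −78 → 0 °C; then 14 (1.2 equiv), [Ir(cod)Cl]2 (2 mol%), (Sa,Sc,Sc)-phosphoramidite (4 mol%, pre-activated with n-PrNH2), THF, rt
Reagents that add atoms: none
Why: Iridium-catalysed asymmetric allylic etherification, in which the phenoxide attacks the substituted terminus of the (π-cinnamyl)Ir–phosphoramidite complex to give the branched ether, and the ligand controls the new stereocentre (future C2, S).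

Step 12
Reactants: 16 (6S)-6-[(1S,2S)-2-[(2,2-di-tert-butyl-4-methylidene-5-{[(1S)-1-phenylprop-2-en-1-yl]oxy}-4H-1,3,2-benzodioxasilin-7-yl)oxy]-1-(TBS-oxy)-2-phenylethyl]-5,6-dihydro-2H-pyran-2-one
Product: 17 (2S)-2-phenyl-2H-chromene in which O4 (enol) and O5 are bridged by tBu2Si and O7 carries the (1S,2S)-side chain of 12 (silylene enol ether of TBS-protected 18)
Conditions: Hoveyda–Grubbs II (10 mol%), 1,4-benzoquinone (20 mol%), PhMe (5 mM), 80 °C, Ar sparge
Reagents that add atoms: none
Why: Ring-closing olefin metathesis: the Ru alkylidene loads on the monosubstituted vinyl group of the O1–C2 arm, undergoes intramolecular [2+2] with the 1,1-disubstituted silyl enol ether C4=CH2 and cycloreverts to give the C3=C4 bond and Ru=CH2, which leaves as ethene. The closest known reactions are the ring-closing metathesis of silyl enol ethers with terminal alkenes to cyclic silyl enol ethers and the metathesis route from ortho-alkenyl aryl allyl ethers to 2H-chromenes. Ring C (O1, C2, C3, C4, C4a, C8a) is closed as a six-membered ring by C3=C4 bond formation, the ring size being fixed by the ortho relationship of the two arms on ring A. No stereocentre is created: C2, set in step 11, has no bond made or broken, cannot epimerise under the neutral conditions, and the chalcone/flavanone equilibrium that could scramble it is never entered. The step needs site selectivity for the vinyl/enol ether pair over the endocyclic, electron-poor lactone alkene, and a productive approach to the hindered enol ether; the silylene ring holds C4=CH2 coplanar with ring A and directed at the allyl arm, its terminal CH2 is the only accessible acceptor (giving Ru=CH2 rather than a Fischer carbene), and the lactone C=C is a poor partner for Ru alkylidenes.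

Step 13
Reactants: 17 (2S)-2-phenyl-2H-chromene in which O4 (enol) and O5 are bridged by tBu2Si and O7 carries the (1S,2S)-side chain of 12
Product: 18 (2S)-5-hydroxy-7-{(1S,2S)-2-hydroxy-2-[(2S)-6-oxo-3,6-dihydro-2H-pyran-2-yl]-1-phenylethoxy}-2-phenyl-2,3-dihydro-4H-chromen-4-one (CNP0113500.1)
Conditions: HF·pyridine (excess), THF/pyridine, 0 °C → rt
Reagents that add atoms: none
Why: Global fluoride-mediated desilylation, which cleaves both Si–O bonds of the silylene (the enol tautomerises to the C4 ketone by protonation at C3 and the 5-OH is released) and the C7 TBS ether; the weakly acidic medium should prevent retro-oxa-Michael opening, so C2 is retained.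

**Compound list**

1 | (2S,3S)-3-phenylglycidol | OC[C@@H]1O[C@H]1c1ccccc1 | starting material
2 | (2S,3R)-3-[(4-methoxybenzyl)oxy]-3-phenylpropane-1,2-diol | OC[C@H](O)[C@H](OCc1ccc(OC)cc1)c1ccccc1 | intermediate
3 | (2S,3R)-1,2-bis(TBS-oxy)-3-(PMB-oxy)-3-phenylpropane | CC(C)(C)[Si](C)(C)OC[C@H](O[Si](C)(C)C(C)(C)C)[C@H](OCc1ccc(OC)cc1)c1ccccc1 | intermediate
4 | (2S,3R)-2-(TBS-oxy)-3-(PMB-oxy)-3-phenylpropan-1-ol | OC[C@H](O[Si](C)(C)C(C)(C)C)[C@H](OCc1ccc(OC)cc1)c1ccccc1 | intermediate
5 | (2R,3R)-2-(TBS-oxy)-3-(PMB-oxy)-3-phenylpropanal | O=C[C@H](O[Si](C)(C)C(C)(C)C)[C@H](OCc1ccc(OC)cc1)c1ccccc1 | intermediate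
6 | diisopinocampheylborinate of 7 | C=CC[C@H](OB([C@@H]1C[C@@H]2C[C@H]([C@H]1C)C2(C)C)[C@@H]1C[C@@H]2C[C@H]([C@H]1C)C2(C)C)[C@H](O[Si](C)(C)C(C)(C)C)[C@H](OCc1ccc(OC)cc1)c1ccccc1 | intermediate
7 | (1R,2S,3S)-2-(TBS-oxy)-1-(PMB-oxy)-1-phenylhex-5-en-3-ol | C=CC[C@H](O)[C@H](O[Si](C)(C)C(C)(C)C)[C@H](OCc1ccc(OC)cc1)c1ccccc1 | intermediate
8 | (1R,2S,3S)-2-(TBS-oxy)-1-(PMB-oxy)-1-phenylhex-5-en-3-yl acrylate | C=CC[C@H](OC(=O)C=C)[C@H](O[Si](C)(C)C(C)(C)C)[C@H](OCc1ccc(OC)cc1)c1ccccc1 | intermediate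
9 | (6S)-6-[(1S,2R)-1-(TBS-oxy)-2-(PMB-oxy)-2-phenylethyl]-5,6-dihydro-2H-pyran-2-one | O=C1C=CC[C@@H]([C@H](O[Si](C)(C)C(C)(C)C)[C@H](OCc2ccc(OC)cc2)c2ccccc2)O1 | intermediate
10 | (6S)-6-[(1R,2R)-1-(TBS-oxy)-2-hydroxy-2-phenylethyl]-5,6-dihydro-2H-pyran-2-one | O=C1C=CC[C@@H]([C@H](O[Si](C)(C)C(C)(C)C)[C@H](O)c2ccccc2)O1 | intermediate
11 | 2',4',6'-trihydroxyacetophenone | CC(=O)c1c(O)cc(O)cc1O | starting material
12 | (6S)-6-[(1S,2S)-2-(4-acetyl-3,5-dihydroxyphenoxy)-1-(TBS-oxy)-2-phenylethyl]-5,6-dihydro-2H-pyran-2-one | O=C1C=CC[C@@H]([C@H](O[Si](C)(C)C(C)(C)C)[C@@H](Oc2cc(O)c(C(C)=O)c(O)c2)c2ccccc2)O1 | intermediate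
13 | silylene enol ether: (6S)-6-[(1S,2S)-2-[(2,2-di-tert-butyl-5-hydroxy-4-methylidene-4H-1,3,2-benzodioxasilin-7-yl)oxy]-1-(TBS-oxy)-2-phenylethyl]-5,6-dihydro-2H-pyran-2-one | O=C1C=CC[C@@H]([C@H](O[Si](C)(C)C(C)(C)C)[C@@H](Oc2cc3c(c(O)c2)C(=C)O[Si](C(C)(C)C)(C(C)(C)C)O3)c2ccccc2)O1 | intermediate
14 | (E)-cinnamyl methyl carbonate | COC(=O)OC/C=C/c1ccccc1 | starting material
15 | lithium phenoxide of 13 | O=C1C=CC[C@@H]([C@H](O[Si](C)(C)C(C)(C)C)[C@@H](Oc2cc3c(c([O-])c2)C(=C)O[Si](C(C)(C)C)(C(C)(C)C)O3)c2ccccc2)O1.[Li+] | intermediate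
16 | (S)-1-phenylallyl ether of 13: (6S)-6-[(1S,2S)-2-[(2,2-di-tert-butyl-4-methylidene-5-{[(1S)-1-phenylprop-2-en-1-yl]oxy}-4H-1,3,2-benzodioxasilin-7-yl)oxy]-1-(TBS-oxy)-2-phenylethyl]-5,6-dihydro-2H-pyran-2-one | O=C1C=CC[C@@H]([C@H](O[Si](C)(C)C(C)(C)C)[C@@H](Oc2cc3c(c(O[C@@H](C=C)c4ccccc4)c2)C(=C)O[Si](C(C)(C)C)(C(C)(C)C)O3)c2ccccc2)O1 | intermediate
17 | (2S)-2-phenyl-2H-chromene with O4/O5 bridged by tBu2Si and the TBS-protected (1S,2S)-side chain on O7 | O=C1C=CC[C@@H]([C@H](O[Si](C)(C)C(C)(C)C)[C@@H](Oc2cc3c4c(c2)O[C@H](c2ccccc2)C=C4O[Si](C(C)(C)C)(C(C)(C)C)O3)c2ccccc2)O1 | intermediate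
18 | (2S)-5-hydroxy-7-{(1S,2S)-2-hydroxy-2-[(2S)-6-oxo-3,6-dihydro-2H-pyran-2-yl]-1-phenylethoxy}-2-phenyl-2,3-dihydro-4H-chromen-4-one | O=C1C=CC[C@@H]([C@H](O)[C@@H](Oc2cc(O)c3c(c2)O[C@H](c2ccccc2)CC3=O)c2ccccc2)O1 | target

**Step count and risks**

Total step count: 13. Longest linear sequence: 13 (steps 1–13 from 1; 11 and 14 are purchased).

Steps most likely to fail:

Step 11 (Ir allylic etherification). The hindered phenoxide may turn over slowly, attack the linear terminus or react through a ring carbon. The branched ether may lose enantiopurity by reversible ionisation. The methoxide released may attack the silylene. Fallback, setting out from 13: a Mitsunobu etherification of the free phenol with commercial (R)-1-phenylprop-2-yn-1-ol (PPh3, DIAD, PhMe, 0 °C → rt; inversion) should give the (S)-propargyl aryl ether F1. Lindlar semihydrogenation (H2, Pd/CaCO3–Pb, quinoline, EtOAc) of the terminal alkyne then returns to the route at 16. The stereocentre then comes from a purchased alcohol instead of a catalyst.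

Step 12 (enol ether RCM). Initiation or ring closure at the hindered 1,1-disubstituted enol ether may be slow, the catalyst may be trapped as a Fischer carbene, or the allyl ether may isomerise. Fallback, setting out from 12 (it also bypasses the silylene): a BF3·OEt2-mediated Claisen–Schmidt condensation with benzaldehyde in dioxane at rt should give the 2',6'-dihydroxychalcone F2. A cinchona-derived bifunctional squaramide (10 mol%, PhMe, 0 °C) should then effect the 6-endo oxa-Michael cyclisation to the TBS-protected flavanone F3, whose C2 configuration would have to be secured by catalyst choice and separation of the C2 epimer. HF·pyridine desilylation comes back to the route at 18.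

Step 9 (Mitsunobu). The activated β-silyloxy benzylic alcohol may eliminate, the TBS group may migrate from O7 to O8, inversion may be incomplete through ionisation, or a chelated ortho-OH may be alkylated. Fallback, setting out from 10: mesylation (MsCl, Et3N, CH2Cl2, −20 °C; retention) should give the benzylic mesylate F4. Displacement with the caesium 4-phenoxide of 11 (Cs2CO3, DMF, rt; SN2, inversion) comes back to the route at 12.

Further compounds
F1 | step 11 | (S)-1-phenylprop-2-yn-1-yl ether of 13 | O=C1C=CC[C@@H]([C@H](O[Si](C)(C)C(C)(C)C)[C@@H](Oc2cc3c(c(O[C@@H](C#C)c4ccccc4)c2)C(=C)O[Si](C(C)(C)C)(C(C)(C)C)O3)c2ccccc2)O1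
F2 | step 12 | (E)-chalcone from 12 and benzaldehyde | O=C1C=CC[C@@H]([C@H](O[Si](C)(C)C(C)(C)C)[C@@H](Oc2cc(O)c(C(=O)/C=C/c3ccccc3)c(O)c2)c2ccccc2)O1
F3 | step 12 | TBS ether of 18 at the side-chain hydroxyl | O=C1C=CC[C@@H]([C@H](O[Si](C)(C)C(C)(C)C)[C@@H](Oc2cc(O)c3c(c2)O[C@H](c2ccccc2)CC3=O)c2ccccc2)O1
F4 | step 9 | methanesulfonate of 10 | O=C1C=CC[C@@H]([C@H](O[Si](C)(C)C(C)(C)C)[C@H](OS(C)(=O)=O)c2ccccc2)O1
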